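Which flask still holds the most intermediate at the end of its time, when the starting material leaves by two routes at once?

| setting | red | blue | Saturday's | Friday's | Sunday's | Wednesday's |
|---|---|---|---|---|---|---|
| starting material | 0.19 M | 0.43 M | 0.29 M | 0.29 M | 0.29 M | 0.29 M |
| protic impurity | 0.29 M | 0.29 M | 0.290 M | 0.290 M | 0.290 M | 0.290 M |
| temperature | 62 °C | 112 °C | 130 °C | 70 °C | 100 °C | 40 °C |
| remark | run made earlier | run made earlier |  |  |  |  |
| time |  |  | 6.0 h | 6.0 h | 6.0 h | 6.0 h |

| run | time / h | intermediate / % | target / % |
|---|---|---|---|
| red | 15.0 | 4.6 | 0.3 |
| red | 30.0 | 7.7 | 0.7 |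
| red | 40.0 | 10.2 | 0 |
| red | 60.0 | 12.9 | 0.7 |
| red | 72.0 | 15.6 | 0 |
| red | 96.0 | 18.8 | 0 |
| red | 120 | 20.4 | 0 |
| blue | 0.667 | 25.9 | 0.1 |
| blue | 1.00 | 30.5 | 1.0 |
| blue | 1.50 | 35.1 | 0.3 |
| blue | 2.50 | 34.0 | 1.1 |
| blue | 4.00 | 24.2 | 1.3 |
| blue | 6.00 | 13.7 | 2.0 |
| blue | 10.0 | 4.6 | 0.9 |

(each reading ± 0.5 percentage points)

1. the best flask by amount of intermediate, in percent of the starting material charged; "all alike" if 1.5 percentage points covers them all (Saturday's / Friday's / Sunday's / Wednesday's / all alike)
2. amount of intermediate at the end, in percent of the starting material charged, Saturday's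
3. amount of intermediate at the end, in percent of the starting material charged, Friday's
4. amount of intermediate at the end, in percent of the starting material charged, Sunday's
5. amount of intermediate at the end, in percent of the starting material charged, Wednesday's

- candidate steps: starting material -> intermediate; intermediate -> target; starting material + protic impurity -> quenched substrate; intermediate -> decomposed reagent; target -> over-reaction product

The meeting opened with the proposal to write the balance of the starting material, which goes to intermediate by a first-order step and to quenched substrate with the protic impurity, a step that counts as pseudo-first-order while the impurity, 0.29 M in both earlier runs, stays near its charge. One colleague read the red run: since its intermediate at 120 h is 20.4% against 12.9% at half that time, the curve, its slow decay neglected, flattens towards a share of 30.8%, with a total loss constant of 0.00904 h⁻¹. Another read the blue run: its tail falls at 0.273 h⁻¹ and extrapolates back to 70.4%, and with the reading at 1.00 h this gives a total loss of 1.11 h⁻¹ and a share of 53.2%.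

The share quenched over the share made into intermediate then came to 2.24 in red and a lower 0.880 in blue. Interpolating its logarithm linearly in temperature, the meeting agreed to carry Sunday's quench odds, the rate of quenching over the rate of making intermediate with the impurity at its charge, 1.10, with Friday's at 1.93.

My own reckoning interpolates the total loss the same way, to 0.351 h⁻¹ for Sunday's, and assumes the intermediate's decay scales alike, to 0.0859 h⁻¹. That gives 29.9% for Sunday's and, with the decay neglected, 3.77% for Friday's. Saturday's is hotter than blue, which held 13.7% at 6.00 h, and Wednesday's is colder than red, whose early slope would give 1.84%, so I expect Sunday's to be best.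

The forecast gave 32% for Sunday's, 4.7% for Friday's, 0.1% for Saturday's and 0.1% for Wednesday's, and concluded “Sunday's flask is clearly best”.

The flasks give 33.9% for Sunday's, 4.38% for Friday's, 0% for Saturday's and 0.110% for Wednesday's.

    starting material → intermediate (k = 0.185 h⁻¹, Ea = 112 kJ mol⁻¹)
    intermediate → target (k = 0.00533 h⁻¹, Ea = 129 kJ mol⁻¹)
    starting material + protic impurity → quenched substrate (k = 0.607 M⁻¹ h⁻¹, Ea = 86.0 kJ mol⁻¹)
    intermediate → decomposed reagent (k = 0.0877 h⁻¹, Ea = 128 kJ mol⁻¹)
    target → over-reaction product (k = 0.0457 h⁻¹, Ea = 129 kJ mol⁻¹)
    (constants at 100 °C)

At 6.00 h Sunday's holds 36.8% of quenched substrate against 48.2% of intermediate and what came from it, a ratio of 0.763 that is lower than the reckoned quench odds of 1.10 at the charge and higher than the 0.693 those odds become with 63% of the impurity's own charge left. Friday's, with 92% of the impurity's own charge left, holds 8.37% of quenched substrate against 4.41% of intermediate and decomposed reagent, a ratio of 1.90 that is lower than its reckoned quench odds of 1.93 at the charge and higher than the 1.78 those odds become with that impurity left.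

The earlier runs and the new flask were generated by integration with made-up constants.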